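**Retrosynthetic overview**
- Feature: ring B (the phenol ring: C1 OH, C2 aryloxy, C3 methyl, C4 methoxy, C5 H, C6 isopropyl) has its two oxygens para on C1 and C4. It is a differentiated hydroquinone in which C1–C4 map onto the four carbons of a squarate and C5–C6 onto a 1,1-disubstituted alkene.
- Endgame: removal of a silyl group from the C1 oxygen and O-methylation at C4 lead back to a hydroquinone silylated only on the C1 oxygen.
- Key disconnection: the C4–C5 bond of ring B, traced back to a 4-alkenyl-4-silyloxycyclobutenone that opens (4π) and recloses (6π) on heating.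
- The cyclobutenone comes from a 3-aryloxy-4-methylcyclobutenedione and 3-methylbut-1-en-2-yllithium (C1–C6 bond). The dione comes from dimethyl squarate (methyllithium, hydrolysis, chloride, phenol substitution) and 4-methoxythymol (thymol, bromination, methoxylation).
- Ring order: ring A is bought intact as thymol and the four-membered ring as the squarate; ring B is the only ring formed, in step 8.

Key step: step 8

Remark: the target is achiral, so the single stereocentre of the cyclobutenone intermediates is carried as a racemate and disappears on aromatisation; 2-bromo-3-methylbut-1-ene is taken as a purchasable reagent.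

**Route**

Step 1
Reactants: 1 thymol (2-isopropyl-5-methylphenol)
Product: 2 4-bromo-2-isopropyl-5-methylphenol
Conditions: NBS (1.0 equiv), MeCN, 0 °C to rt
Reagents that add atoms: N-bromosuccinimide, O=C1CCC(=O)N1Br
Why: Electrophilic aromatic bromination of a phenol goes para to the hydroxyl, which in thymol is the activated position least shielded by the isopropyl group.

Step 2
Reactants: 2 4-bromo-2-isopropyl-5-methylphenol
Product: 3 2-isopropyl-4-methoxy-5-methylphenol (4-methoxythymol)
Conditions: NaOMe (5 equiv), CuBr (10 mol %), DMF–MeOH, 110 °C, N2; then aq HCl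
Reagents that add atoms: sodium methoxide, C[O-].[Na+]
Why: Copper-catalysed Ullmann-type methoxylation of an aryl bromide, which 2-alkyl-4-bromophenols undergo as their phenoxides without protection, places the methoxy group unambiguously para to the free hydroxyl.

Step 3
Reactants: 4 dimethyl squarate
Product: 7 3-methoxy-4-methylcyclobut-3-ene-1,2-dione, via lithium alkoxide 5 (not isolated), via hydroxycyclobutenone 6 (not isolated)
Conditions: MeLi (1.05 equiv), THF, −78 °C; 2 M HCl quench; then conc. HCl (cat.), CH2Cl2, rt
Reagents that add atoms: methyllithium, [Li]C; water, O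
Why: 1,2-Addition of an organolithium to one squarate carbonyl, followed by acid-promoted ionisation of the tertiary carbinol, attack of water at the methoxy-stabilised allyl terminus and loss of methanol, is the standard passage from a squarate ester to a 3-alkoxy-4-alkylcyclobutenedione.

Step 4
Reactants: 7 3-methoxy-4-methylcyclobut-3-ene-1,2-dione
Product: 8 3-hydroxy-4-methylcyclobut-3-ene-1,2-dione
Conditions: 2 M aq HCl, MeCN, 50 °C; evaporate
Reagents that add atoms: water, O
Why: Acid hydrolysis of the vinylogous methyl ester proceeds by addition of water at the methoxy-bearing carbon and loss of methanol, as in the hydrolysis of squarate esters, and leaves the strongly acidic vinylogous acid.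

Step 5
Reactants: 8 3-hydroxy-4-methylcyclobut-3-ene-1,2-dione; 3 2-isopropyl-4-methoxy-5-methylphenol
Product: 10 3-(2-isopropyl-4-methoxy-5-methylphenoxy)-4-methylcyclobut-3-ene-1,2-dione, via chlorocyclobutenedione 9 (not isolated)
Conditions: (COCl)2 (1.3 equiv), DMF (cat.), CH2Cl2, 0 °C to rt, evaporate; then 3, i-Pr2NEt, CH2Cl2, −40 to 0 °C
Reagents that add atoms: none
Why: The vinylogous acid is turned into its vinylogous acid chloride as a carboxylic acid would be, and the phenol then displaces chloride by addition–elimination at the β-carbon of the enedione, an acylation-like substitution fast enough to accept the ortho-isopropyl phenol.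

Step 6
Reactants: 11 2-bromo-3-methylbut-1-ene; 10 3-(2-isopropyl-4-methoxy-5-methylphenoxy)-4-methylcyclobut-3-ene-1,2-dione
Product: 14 4-hydroxy-3-(2-isopropyl-4-methoxy-5-methylphenoxy)-2-methyl-4-(3-methylbut-1-en-2-yl)cyclobut-2-en-1-one (racemic), via 3-methylbut-1-en-2-yllithium 12 (not isolated), via lithium alkoxide 13 (not isolated)
Conditions: 11, t-BuLi (2.0 equiv), Et2O, −78 °C; cannulate into 10, THF, −78 °C; sat. aq NH4Cl, −78 °C
Reagents that add atoms: none
Why: Bromine–lithium exchange gives the alkenyllithium, which adds 1,2 to the ketone beside the aryloxy carbon because the other carbonyl is deactivated as a vinylogous ester (the regiochemistry established for 3-alkoxy-4-alkylcyclobutenediones); the new quaternary stereocentre forms as a racemate and is erased in step 8.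

Step 7
Reactants: 14 4-hydroxy-3-(2-isopropyl-4-methoxy-5-methylphenoxy)-2-methyl-4-(3-methylbut-1-en-2-yl)cyclobut-2-en-1-one
Product: 15 4-(tert-butyldimethylsilyloxy)-3-(2-isopropyl-4-methoxy-5-methylphenoxy)-2-methyl-4-(3-methylbut-1-en-2-yl)cyclobut-2-en-1-one (racemic)
Conditions: TBSOTf (1.5 equiv), 2,6-lutidine (3 equiv), CH2Cl2, −78 to 0 °C
Reagents that add atoms: tert-butyldimethylsilyl trifluoromethanesulfonate, CC(C)(C)[Si](C)(C)OS(=O)(=O)C(F)(F)F
Why: A silyl triflate with a hindered pyridine base is the standard reagent pair for silylating tertiary alcohols, and the buffered, cold conditions avoid ionisation of the carbinol.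

Step 8
Reactants: 15 4-(tert-butyldimethylsilyloxy)-3-(2-isopropyl-4-methoxy-5-methylphenoxy)-2-methyl-4-(3-methylbut-1-en-2-yl)cyclobut-2-en-1-one
Product: 18 4-(tert-butyldimethylsilyloxy)-5-isopropyl-3-(2-isopropyl-4-methoxy-5-methylphenoxy)-2-methylphenol, via dienylketene 16 (not isolated), via cyclohexadienone 17 (not isolated)
Conditions: p-xylene (0.02 M, degassed), 138 °C, Ar
Reagents that add atoms: none
Why: Heating should open the cyclobutenone by conrotatory 4π electrocyclic cleavage of the bond between the carbonyl carbon and the silyloxy carbon to give dienylketene 16, whose ketene carbon then bonds to the terminal methylene in a disrotatory 6π electrocyclisation, and the cyclohexa-2,4-dienone 17 tautomerises to the phenol, which makes the sequence irreversible. This is the Moore rearrangement of squarate-derived 4-alkenyl-4-oxycyclobutenones, the established thermal route to monoprotected hydroquinones. Ring B is closed by this six-membered 6π electrocyclic closure, which forms the bond between the former carbonyl carbon (C4 of ring B) and the alkene CH2 (C5). No stereocentre is created, and the one quaternary stereocentre of 15 becomes an aromatic carbon. The step needs the alkenyl group to rotate inward toward the ketene, and this is secured by the strong preference of the donor silyloxy group for outward rotation in the ring opening. Regiochemistry is fixed by connectivity, so the silyl ether ends on the oxygen flanked by isopropyl and aryloxy and the free hydroxyl on the carbon flanked by methyl and hydrogen.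

Step 9
Reactants: 18 4-(tert-butyldimethylsilyloxy)-5-isopropyl-3-(2-isopropyl-4-methoxy-5-methylphenoxy)-2-methylphenol
Product: 19 tert-butyl[6-isopropyl-2-(2-isopropyl-4-methoxy-5-methylphenoxy)-4-methoxy-3-methylphenoxy]dimethylsilane
Conditions: MeI (3 equiv), K2CO3, acetone, 50 °C
Reagents that add atoms: iodomethane, CI
Why: Williamson methylation of the only free phenol, which sits between a methyl group and a hydrogen and is readily accessible, while the di-ortho-substituted aryl silyl ether should be inert to carbonate in dry acetone.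

Step 10
Reactants: 19 tert-butyl[6-isopropyl-2-(2-isopropyl-4-methoxy-5-methylphenoxy)-4-methoxy-3-methylphenoxy]dimethylsilane
Product: 20 6-isopropyl-2-(2-isopropyl-4-methoxy-5-methylphenoxy)-4-methoxy-3-methylphenol (target)
Conditions: TBAF (1.2 equiv), AcOH (1.2 equiv), THF, 0 °C to rt
Reagents that add atoms: none
Why: Fluoride cleaves the aryl silyl ether at silicon, and the acetic acid buffer keeps the electron-rich phenol from standing as its air-sensitive phenoxide.

**Compound list**
1 | thymol (2-isopropyl-5-methylphenol) | CC(C)c1ccc(C)cc1O | starting material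
2 | 4-bromo-2-isopropyl-5-methylphenol | CC(C)c1cc(Br)c(C)cc1O | intermediate
3 | 2-isopropyl-4-methoxy-5-methylphenol (4-methoxythymol) | COc1cc(C(C)C)c(O)cc1C | intermediate
4 | dimethyl squarate (3,4-dimethoxycyclobut-3-ene-1,2-dione) | COC1=C(OC)C(=O)C1=O | starting material
5 | lithium 2,3-dimethoxy-1-methyl-4-oxocyclobut-2-en-1-olate (racemic) | [Li]OC1(C)C(OC)=C(OC)C1=O | intermediate
6 | 4-hydroxy-2,3-dimethoxy-4-methylcyclobut-2-en-1-one (racemic) | OC1(C)C(OC)=C(OC)C1=O | intermediate
7 | 3-methoxy-4-methylcyclobut-3-ene-1,2-dione | COC1=C(C)C(=O)C1=O | intermediate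
8 | 3-hydroxy-4-methylcyclobut-3-ene-1,2-dione | OC1=C(C)C(=O)C1=O | intermediate
9 | 3-chloro-4-methylcyclobut-3-ene-1,2-dione | ClC1=C(C)C(=O)C1=O | intermediate
10 | 3-(2-isopropyl-4-methoxy-5-methylphenoxy)-4-methylcyclobut-3-ene-1,2-dione | COc1cc(C(C)C)c(OC2=C(C)C(=O)C2=O)cc1C | intermediate
11 | 2-bromo-3-methylbut-1-ene | CC(C)C(Br)=C | starting material
12 | 3-methylbut-1-en-2-yllithium | [Li]C(=C)C(C)C | intermediate
13 | lithium 2-(2-isopropyl-4-methoxy-5-methylphenoxy)-3-methyl-1-(3-methylbut-1-en-2-yl)-4-oxocyclobut-2-en-1-olate (racemic) | [Li]OC1(C(=C)C(C)C)C(=O)C(C)=C1Oc1cc(C)c(OC)cc1C(C)C | intermediate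
14 | 4-hydroxy-3-(2-isopropyl-4-methoxy-5-methylphenoxy)-2-methyl-4-(3-methylbut-1-en-2-yl)cyclobut-2-en-1-one (racemic) | C=C(C(C)C)C1(O)C(=O)C(C)=C1Oc1cc(C)c(OC)cc1C(C)C | intermediate
15 | 4-(tert-butyldimethylsilyloxy)-3-(2-isopropyl-4-methoxy-5-methylphenoxy)-2-methyl-4-(3-methylbut-1-en-2-yl)cyclobut-2-en-1-one (racemic) | C=C(C(C)C)C1(O[Si](C)(C)C(C)(C)C)C(=O)C(C)=C1Oc1cc(C)c(OC)cc1C(C)C | intermediate
16 | (3Z)-4-(tert-butyldimethylsilyloxy)-5-isopropyl-3-(2-isopropyl-4-methoxy-5-methylphenoxy)-2-methylhexa-1,3,5-trien-1-one (dienylketene) | O=C=C(C)/C(Oc1cc(C)c(OC)cc1C(C)C)=C(\C(=C)C(C)C)O[Si](C)(C)C(C)(C)C | intermediate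
17 | 4-(tert-butyldimethylsilyloxy)-5-isopropyl-3-(2-isopropyl-4-methoxy-5-methylphenoxy)-2-methylcyclohexa-2,4-dien-1-one | O=C1CC(C(C)C)=C(O[Si](C)(C)C(C)(C)C)C(Oc2cc(C)c(OC)cc2C(C)C)=C1C | intermediate
18 | 4-(tert-butyldimethylsilyloxy)-5-isopropyl-3-(2-isopropyl-4-methoxy-5-methylphenoxy)-2-methylphenol | CC(C)c1cc(O)c(C)c(Oc2cc(C)c(OC)cc2C(C)C)c1O[Si](C)(C)C(C)(C)C | intermediate
19 | tert-butyl[6-isopropyl-2-(2-isopropyl-4-methoxy-5-methylphenoxy)-4-methoxy-3-methylphenoxy]dimethylsilane | CC(C)c1cc(OC)c(C)c(Oc2cc(C)c(OC)cc2C(C)C)c1O[Si](C)(C)C(C)(C)C | intermediate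
20 | 6-isopropyl-2-(2-isopropyl-4-methoxy-5-methylphenoxy)-4-methoxy-3-methylphenol | COc1cc(C(C)C)c(Oc2c(C)c(OC)cc(C(C)C)c2O)cc1C | target

**Step count and risks**

Total step count: 10. Longest linear sequence: 8 steps (steps 3–10 from dimethyl squarate). The two-step thymol branch joins in step 5 and the alkenyl bromide enters in step 6.

Steps most likely to fail:

1. Step 6. The alkenyllithium may attack at the wrong site: addition to the vinylogous-ester carbonyl, or addition–elimination at the aryloxy carbon that expels the aryloxide, a better leaving group than the alkoxides for which the selectivity is established. The fallback sets out from 7 (with 12 made as in step 6) and comes back at 15; it installs the aryl ether after the carbon–carbon bond. Alkenyllithium 12 is added to methoxy dione 7 (THF, −78 °C), where methoxide is a poor leaving group, to give 4-hydroxy-3-methoxy-2-methyl-4-(3-methylbut-1-en-2-yl)cyclobut-2-en-1-one F1. Silylation (TBSOTf, 2,6-lutidine) should give 4-(tert-butyldimethylsilyloxy)-3-methoxy-2-methyl-4-(3-methylbut-1-en-2-yl)cyclobut-2-en-1-one F2. LiOH in aqueous THF at 0 °C and careful acidification should cleave the vinylogous ester to 4-(tert-butyldimethylsilyloxy)-3-hydroxy-2-methyl-4-(3-methylbut-1-en-2-yl)cyclobut-2-en-1-one F3. Its enolate is mirror-symmetric, so no regiochemical question remains. Oxalyl chloride with catalytic DMF then gives 4-(tert-butyldimethylsilyloxy)-3-chloro-2-methyl-4-(3-methylbut-1-en-2-yl)cyclobut-2-en-1-one F4, and 4-methoxythymol 3 with i-Pr2NEt displaces chloride by addition–elimination to give 15.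

2. Step 8. Closure of the congested dienylketene (isopropyl on the alkene, silyloxy and a bulky aryloxy on the diene) may be slow, so that the ketene is lost to dimerisation or to adventitious nucleophiles before the ring forms. The fallback sets out from 3 and comes back at 20; it makes ring B from a second molecule of 4-methoxythymol and forms the diaryl ether by copper catalysis. Bromination of 3 with NBS ortho to the hydroxyl should give 2-bromo-6-isopropyl-4-methoxy-3-methylphenol F5. Benzylation (BnBr, K2CO3, DMF) gives 1-(benzyloxy)-2-bromo-6-isopropyl-4-methoxy-3-methylbenzene F6. Ullmann diaryl ether coupling of this bromide with 3 (CuI, N,N-dimethylglycine, Cs2CO3, dioxane, 110 °C) should give 1-(benzyloxy)-6-isopropyl-2-(2-isopropyl-4-methoxy-5-methylphenoxy)-4-methoxy-3-methylbenzene F7, and hydrogenolysis (H2, Pd/C, EtOAc) gives 20.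

3. Step 7. Silylation of the crowded tertiary alcohol may stall, or the Lewis-acidic silyl triflate may trigger ionisation or ring opening of the hydroxycyclobutenone. The fallback sets out from 14 and comes back at 20; it drops the protecting group and tells the two oxygens apart by sterics. Heating unprotected 14 (toluene, 110 °C, Ar) should give, by the same ring expansion, 5-isopropyl-3-(2-isopropyl-4-methoxy-5-methylphenoxy)-2-methylbenzene-1,4-diol F8. Monomethylation (MeI, 1.0 equiv, K2CO3, acetone, Ar) should then take place at the hydroxyl flanked by methyl and hydrogen, the other being shielded by isopropyl and aryloxy, to give 20.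

**Further compounds**
F1 | step 6 | 4-hydroxy-3-methoxy-2-methyl-4-(3-methylbut-1-en-2-yl)cyclobut-2-en-1-one (racemic) | C=C(C(C)C)C1(O)C(=O)C(C)=C1OC
F2 | step 6 | 4-(tert-butyldimethylsilyloxy)-3-methoxy-2-methyl-4-(3-methylbut-1-en-2-yl)cyclobut-2-en-1-one (racemic) | C=C(C(C)C)C1(O[Si](C)(C)C(C)(C)C)C(=O)C(C)=C1OC
F3 | step 6 | 4-(tert-butyldimethylsilyloxy)-3-hydroxy-2-methyl-4-(3-methylbut-1-en-2-yl)cyclobut-2-en-1-one (racemic) | C=C(C(C)C)C1(O[Si](C)(C)C(C)(C)C)C(=O)C(C)=C1O
F4 | step 6 | 4-(tert-butyldimethylsilyloxy)-3-chloro-2-methyl-4-(3-methylbut-1-en-2-yl)cyclobut-2-en-1-one (racemic) | C=C(C(C)C)C1(O[Si](C)(C)C(C)(C)C)C(=O)C(C)=C1Cl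
F5 | step 8 | 2-bromo-6-isopropyl-4-methoxy-3-methylphenol | COc1cc(C(C)C)c(O)c(Br)c1C
F6 | step 8 | 1-(benzyloxy)-2-bromo-6-isopropyl-4-methoxy-3-methylbenzene | COc1cc(C(C)C)c(OCc2ccccc2)c(Br)c1C
F7 | step 8 | 1-(benzyloxy)-6-isopropyl-2-(2-isopropyl-4-methoxy-5-methylphenoxy)-4-methoxy-3-methylbenzene | COc1cc(C(C)C)c(Oc2c(C)c(OC)cc(C(C)C)c2OCc2ccccc2)cc1C
F8 | step 7 | 5-isopropyl-3-(2-isopropyl-4-methoxy-5-methylphenoxy)-2-methylbenzene-1,4-diol | CC(C)c1cc(O)c(C)c(Oc2cc(C)c(OC)cc2C(C)C)c1O
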